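# Proposed total synthesis of CNP0139964.1 by an anodic Achmatowicz route to ring C

Chain numbering runs from C1 (alkyne CH) to C15 (ethyl CH3). Ring A is O/C3–C6, ring B is O/C4–C7 and ring C is O/C9–C13. Compound numbers refer to the list after the steps.

Remark on the chemistry: the C8 oxygen is carried as a tert-butyldiphenylsilyl ether, which tolerates the trifluoroacetic acid of step 5 better than a tert-butyldimethylsilyl ether. Hemiketal 8 is drawn as the anomer with axial hydroxyl; its C9 configuration is erased in step 5.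

## Analysis of the target

- **Ring system.** The C15 chain is folded into three ether rings. Rings A and B share C4–C5–C6 and form a 2,5-dioxabicyclo[2.2.1]heptane. Ring C is a tetrahydropyran attached through the bromomethine C8.
- **Stereocentres.** There are nine: 3S, 4S, 6S, 7S, 8R, 9S, 10S, 12R, 13S.
- **Ring C relationships.** The C9 and C13 substituents are cis, and each bromide is trans to its neighbouring alkyl group. All four substituents are therefore equatorial, and the two bromides are cis to each other.
- **Bicycle relationships.** The ethynyl group at C3 is endo, cis to the C4 oxygen on ring A. The C8 branch at C7 is exo. The C7–O and C8–Br bonds are syn in the extended chain, which is the result of an anti addition to a (Z)-C7=C8 alkene.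
- **Sensitive groups.** The three secondary bromides are each β to one or two ether oxygens. They are open to elimination and to oxonium participation. The terminal alkyne and the strained bis-ether add to this.
- **Difficulty.** Three C–Br centres must be set next to oxygen, and the bicycle must be closed without losing them.
- **Feature used.** Ring C has heteroatoms on C10 and C12, a methylene at C11 and a cis C9/C13 pair across the ring oxygen. This is the pattern of a 2,5-disubstituted furan (C9–C12) bearing the C13 carbinol. Oxidative ring expansion of that furan gives the C12 ketone and the C10=C11 alkene.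

## Retrosynthetic reasoning

**Ring A, O–C3 bond.** Target 39 is cut at the O–C3 bond, leading back to mesylate 36. C3 is propargylic and therefore the best SN2 site of the bicycle. Attack by the C6 alkoxide (5-exo-tet) with inversion turns the 3R carbinol into the endo-ethynyl 3S centre. Ring A is closed last because the reverse order would require ring B to close onto the alkene from a rigid ring A. In that case C6–H cannot lie in the alkene plane, and C9 would eclipse C5. A mesylate is chosen over a triflate so that the ring B oxygen does not ionise C3.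

**Ring B, O–C7 and C8–Br bonds.** Alcohol 35 is cut at O–C7 and C8–Br, leading back to (Z)-alkene 33. A bromonium-induced 5-exo etherification places bromine on C8 without an SN2 reaction at a carbon flanked by two ether oxygens. It sets C7 and C8 together. Anti addition to the Z alkene gives the syn O/Br pattern. Allylic 1,3-strain keeps C6–H in the alkene plane, so the tethered C4 oxygen can reach only one face. That face leads to 7S,8R. The acetonide oxygen on C4 is the nucleophile, and the acetal falls away to free the C3 hydroxyl for activation.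

**C6–C7 bond.** Alkene 33 is cut at C6–C7 into alkyne 19 and aldehyde 27. The forward sequence is acetylide addition, oxidation to ynone 30, catalyst-controlled transfer hydrogenation to the 6S alcohol 31 and semi-hydrogenation to the Z alkene 32. C6 is set by the catalyst and the alkene geometry by the alkyne.

**Aldehyde 27 from the chiral pool.** Aldehyde 27 is traced to 2-deoxy-D-ribose 20. Its C3 and C4 become chain C4 (S) and C3 (R). Its methylene is C5, its aldehyde carbon is C6 and its C5 becomes C2. Only C1 has to be added. The cis-acetonide protects both hydroxyls until the etherification.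

**Alkyne 19 and the two ring bromides.** Alkyne 19 comes from dibromide 16 by unmasking and homologating C8. The C10–Br and C12–Br bonds of 16 are cut back to diaxial diol 14. Double inversion turns two axial oxygens into two equatorial bromides. It is done while C8 is a silyloxymethyl group, so that no second ring oxygen is near enough to participate.

**Diol 14 from enone 9.** Diol 14 comes from epoxy alcohol 13 by trans-diaxial hydride opening at C11. Epoxide 13 comes from the cis allylic alcohol 12 by hydroxyl-directed epoxidation. Alcohol 12 comes from enone 9 by 1,2-reduction and inversion. The direct reduction gives the equatorial alcohol 10, so one inversion is needed.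

**Ring C, O–C9 bond (key disconnection).** Enone 9 comes from hemiketal 8 by silane reduction. Hemiketal 8 is cut at the O–C9 bond and unfolded to furyl carbinol 6. The forward reaction oxidises the furan to an ene-dione. The C13 hydroxyl then closes ring C. This single step turns an aromatic ring into a pyranone with functionality on C9, C10/C11 and C12.

**Carbinol 6.** Carbinol 6 comes from ketone 5 by asymmetric transfer hydrogenation. Ketone 5 comes from silyl ether 2 and amide 3, and 2 from furfuryl alcohol 1. The precursor is reached in three routine steps.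

## Alternatives that were turned down

**Alternative 1:** Petasis–Ferrier route to ring A.
- **Disconnection.** The C5–C6 bond of ring A, with both alkynes already in place.
- **Forward key step.** A Lewis acid opens a cyclic enol acetal that links the C3 oxygen to C6. The freed enolate carbon C5 closes onto the alkynyl oxocarbenium carbon C6. The product is tetrahydrofuranone A1.
- **For.** It joins the two halves and makes ring A in one step. The 2,5-cis relationship is the expected one. The C4 ketone sits where the ring B oxygen is needed. On convergence it is stronger than the chosen route.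
- **Against.** Ring C must still be made, for example as 19. The rearrangement must run past two alkynes and two bromides. Ring B would then have to close onto a (Z)-C7=C8 alkene from a preformed ring A. That transition state forces C9 to eclipse C5, and endo attack at C8 would give a less strained [3.2.1] isomer.
- **Comparison.** The chosen route gives up some convergence. In return it closes ring B while the chain is still free and ring A afterwards by SN2, so both closures have a favourable geometry.

**Alternative 2:** Ireland–Claisen ring contraction to ring C.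
- **Disconnection.** The C9–C10 bond of ring C, with the lactone O–C12 bond broken in the same step.
- **Forward key step.** The silyl ketene acetal of a dioxanone rearranges through a boat transition state to dihydropyran acid A2.
- **For.** The cis C9/C13 relationship and the C10 oxygen are set stereospecifically. The C10 oxygen already has the configuration for invertive bromination. C8 arrives as a carboxyl group without a protecting group. On the C10 centre it is stronger than the chosen route, which needs a Mitsunobu correction at C12.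
- **Against.** A2 has only the isolated C11=C12 alkene at C12. The bromide there would need a regioselective and face-selective hydrofunctionalisation cis to the ethyl group. Nothing in A2 enforces either. The dioxanone precursor also takes more steps than 6.
- **Comparison.** The chosen route offers a ketone at C12 and an alkene at C10=C11 directly from the furan, four steps from 1.

**Alternative 3:** Ring expansion of a tetrahydrofuranyl carbinol.
- **Disconnection.** The O–C13 and C12–Br bonds of ring C.
- **Forward key step.** The C13 carbinol of a 2,5-trans tetrahydrofuran is activated. The ring oxygen displaces the leaving group, and bromide opens the oxonium ion at C12. The product A3 is the same compound as 16.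
- **For.** It forms the ring and the C12–Br bond in one stereospecific step. It avoids displacement of an axial sulfonate at C12. On this point it is stronger than the chosen route.
- **Against.** The tetrahydrofuran must already carry four stereocentres, including the C10 bromide or its precursor. Bromide can also open the oxonium ion at C13 and return a tetrahydrofuran.
- **Comparison.** The chosen route reaches 16 in ten steps from 1. All four ring C centres derive from the single C13 centre.

Key step: step 4

## Route

Step 1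
Reactants: 1 furan-2-ylmethanol
Product: 2 tert-butyl(furan-2-ylmethoxy)diphenylsilane
Conditions: TBDPSCl, imidazole, CH2Cl2, 0 °C to rt
Reagents that add atoms: tert-butyl(chloro)diphenylsilane, CC(C)(C)[Si](Cl)(c1ccccc1)c1ccccc1
Why: Silylation of a primary alcohol; the hindered silyl ether should withstand the organolithium, acid, hydride and anodic steps that follow.

Step 2
Reactants: 2 tert-butyl(furan-2-ylmethoxy)diphenylsilane; 3 N-methoxy-N-methylpropanamide
Product: 5 1-[5-({[tert-butyl(diphenyl)silyl]oxy}methyl)furan-2-yl]propan-1-one, via 5-lithiofuran 4 (not isolated)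
Conditions: n-BuLi, THF, −78 to 0 °C; then 3, −78 °C to rt; aq. NH4Cl
Reagents that add atoms: none
Why: A 2-substituted furan is lithiated at the free α-position; Weinreb ketone synthesis, in which the chelated tetrahedral adduct prevents over-addition.

Step 3
Reactants: 5 1-[5-({[tert-butyl(diphenyl)silyl]oxy}methyl)furan-2-yl]propan-1-one
Product: 6 (1S)-1-[5-({[tert-butyl(diphenyl)silyl]oxy}methyl)furan-2-yl]propan-1-ol
Conditions: RuCl[(S,S)-TsDPEN](p-cymene) (cat.), HCO2H/Et3N, rt
Reagents that add atoms: none
Why: Noyori asymmetric transfer hydrogenation of a 2-acylfuran; the furan plays the aryl role, so the (S,S)-catalyst should deliver hydride to give the S carbinol that becomes C13.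

Step 4
Reactants: 6 (1S)-1-[5-({[tert-butyl(diphenyl)silyl]oxy}methyl)furan-2-yl]propan-1-ol
Product: 8 (2S,6S)-6-({[tert-butyl(diphenyl)silyl]oxy}methyl)-2-ethyl-6-hydroxy-2H-pyran-3(6H)-one, via ene-dione 7 (not isolated)
Conditions: undivided cell, graphite anode, stainless-steel cathode, NaBr (mediator), NaHCO3, MeCN/H2O, constant current, slightly more than 2 F/mol, 0 °C to rt
Reagents that add atoms: water, O
Why: Bromide is oxidised at the anode to an electrophilic bromine species that attacks an α-carbon of the electron-rich 2,5-dialkylfuran; water adds at the other α-carbon and loss of HBr, which returns the mediator, gives a dihydrofuran that opens to the (Z)-ene-1,4-dione 7. The C13 hydroxyl then adds to the C9 ketone in a 6-exo-trig closure that forms the O–C9 bond and ring C as hemiketal 8, while water is reduced to H2 at the cathode. The closest known reaction is the Achmatowicz rearrangement, including its bromide-mediated electrochemical variants in aqueous solvent. The only new stereocentre, the C9 hemiketal carbon, is under thermodynamic anomeric control and is erased in step 5; C13 is not touched. The selectivity needed is chemoselective two-electron oxidation of the furan. The furan is the most easily oxidised π-system, the mediator keeps the working potential low, the bicarbonate buffer prevents acid-induced decomposition and the limited charge protects the secondary alcohol, the enone product and the silyl ether. The product carries the C12 ketone and the C10=C11 alkene that address both bromine-bearing carbons of ring C.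

Step 5
Reactants: 8 (2S,6S)-6-({[tert-butyl(diphenyl)silyl]oxy}methyl)-2-ethyl-6-hydroxy-2H-pyran-3(6H)-one
Product: 9 (2S,6S)-6-({[tert-butyl(diphenyl)silyl]oxy}methyl)-2-ethyl-2H-pyran-3(6H)-one
Conditions: Et3SiH, CF3CO2H, CH2Cl2, −40 °C
Reagents that add atoms: none
Why: Ionic hydrogenation of the hemiketal through the C9 oxocarbenium ion; axial hydride delivery on the half-chair with pseudo-equatorial ethyl should give the 2,6-cis ring and so set C9.

Step 6
Reactants: 9 (2S,6S)-6-({[tert-butyl(diphenyl)silyl]oxy}methyl)-2-ethyl-2H-pyran-3(6H)-one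
Product: 10 (2S,3R,6S)-6-({[tert-butyl(diphenyl)silyl]oxy}methyl)-2-ethyl-3,6-dihydro-2H-pyran-3-ol
Conditions: NaBH4, CeCl3·7H2O, MeOH, −78 °C
Reagents that add atoms: none
Why: Luche 1,2-reduction of the enone; the small hydride adds axially, anti to the axial C13–H, and should give the equatorial alcohol trans to the ethyl group, which is the epimer that has to be inverted.

Step 7
Reactants: 10 (2S,3R,6S)-6-({[tert-butyl(diphenyl)silyl]oxy}methyl)-2-ethyl-3,6-dihydro-2H-pyran-3-ol
Product: 12 (2S,3S,6S)-6-({[tert-butyl(diphenyl)silyl]oxy}methyl)-2-ethyl-3,6-dihydro-2H-pyran-3-ol, via 4-nitrobenzoate 11 (not isolated)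
Conditions: 4-O2NC6H4CO2H, PPh3, DIAD, THF, 0 °C to rt; then K2CO3, MeOH, rt
Reagents that add atoms: 4-nitrobenzoic acid, OC(=O)c1ccc(cc1)[N+](=O)[O-]
Why: Mitsunobu inversion of the allylic carbinol by SN2 with the acidic carboxylate, then methanolysis; this should give the pseudo-axial C12 alcohol cis to the ethyl group, which is needed to direct the epoxidation.

Step 8
Reactants: 12 (2S,3S,6S)-6-({[tert-butyl(diphenyl)silyl]oxy}methyl)-2-ethyl-3,6-dihydro-2H-pyran-3-ol
Product: 13 (1S,2R,4S,5R,6R)-2-({[tert-butyl(diphenyl)silyl]oxy}methyl)-4-ethyl-3,7-dioxabicyclo[4.1.0]heptan-5-ol (epoxide, hydroxyl and both alkyl groups on one face)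
Conditions: VO(acac)2 (cat.), t-BuOOH, CH2Cl2, 0 °C to rt
Reagents that add atoms: tert-butyl hydroperoxide, CC(C)(C)OO
Why: Hydroxyl-directed epoxidation of a cyclic allylic alcohol; the pseudo-axial C12 alkoxide binds the metal peroxide and should deliver oxygen to the C10=C11 face syn to it, against the steric bias of the C9 substituent.

Step 9
Reactants: 13 (1S,2R,4S,5R,6R)-2-({[tert-butyl(diphenyl)silyl]oxy}methyl)-4-ethyl-3,7-dioxabicyclo[4.1.0]heptan-5-ol
Product: 14 (2R,3R,5S,6S)-2-({[tert-butyl(diphenyl)silyl]oxy}methyl)-6-ethyloxane-3,5-diol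
Conditions: LiAlH4, THF, 0 °C to rt
Reagents that add atoms: none
Why: Hydride opening of the epoxide under Fürst–Plattner control; only attack at C11 is trans-diaxial in the half-chair that keeps both alkyl groups equatorial, and both epoxide carbons flank an oxygenated carbon so there is no opposing inductive bias. The diaxial 1,3-diol should result.

Step 10
Reactants: 14 (2R,3R,5S,6S)-2-({[tert-butyl(diphenyl)silyl]oxy}methyl)-6-ethyloxane-3,5-diol
Product: 16 tert-butyl{[(2R,3S,5R,6S)-3,5-dibromo-6-ethyloxan-2-yl]methoxy}diphenylsilane, via bis-triflate 15 (not isolated)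
Conditions: Tf2O, pyridine, CH2Cl2, −20 °C; then n-Bu4NBr, toluene, rt
Reagents that add atoms: tetrabutylammonium bromide, [Br-].CCCC[N+](CCCC)(CCCC)CCCC
Why: Double SN2 displacement of axial sulfonates by bromide, as in inversions of axial pyranose triflates; each inversion should give an equatorial bromide, and the axial leaving groups are gauche to the ring C–O bonds so the ring oxygen cannot participate.

Step 11
Reactants: 16 tert-butyl{[(2R,3S,5R,6S)-3,5-dibromo-6-ethyloxan-2-yl]methoxy}diphenylsilane
Product: 17 [(2R,3S,5R,6S)-3,5-dibromo-6-ethyloxan-2-yl]methanol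
Conditions: HF·pyridine, pyridine, THF, 0 °C to rt
Reagents that add atoms: none
Why: Acidic fluoride cleavage of the silyl ether; no base is present that could eliminate the equatorial bromides.

Step 12
Reactants: 17 [(2R,3S,5R,6S)-3,5-dibromo-6-ethyloxan-2-yl]methanol
Product: 18 (2R,3S,5R,6S)-3,5-dibromo-6-ethyloxane-2-carbaldehyde
Conditions: Dess–Martin periodinane, NaHCO3, CH2Cl2, 0 °C
Reagents that add atoms: none
Why: Dess–Martin oxidation under buffered, non-basic conditions; the β-bromo aldehyde is to be used at once without chromatography.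

Step 13
Reactants: 18 (2R,3S,5R,6S)-3,5-dibromo-6-ethyloxane-2-carbaldehyde
Product: 19 (2S,3R,5S,6R)-3,5-dibromo-2-ethyl-6-ethynyloxane
Conditions: Me3SiCHN2, n-BuLi, THF, −78 °C; then 18, −78 to 0 °C; aq. NH4Cl
Reagents that add atoms: (trimethylsilyl)diazomethane, C[Si](C)(C)C=[N+]=[N-]
Why: Colvin homologation; the lithiated diazo reagent adds to the aldehyde at low temperature, Peterson elimination and loss of N2 give an alkylidene carbene, and 1,2-hydrogen shift gives the terminal alkyne with C7 in place.

Step 14
Reactants: 20 2-deoxy-D-ribose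
Product: 21 2-deoxy-3,4-O-isopropylidene-D-ribopyranose
Conditions: 2-methoxypropene, PPTS (cat.), DMF, 0 °C
Reagents that add atoms: 2-methoxypropene, COC(C)=C
Why: Kinetic acetonide formation on the cis-3,4-diol of the pyranose; the anomeric carbon stays as the lactol.

Step 15
Reactants: 21 2-deoxy-3,4-O-isopropylidene-D-ribopyranose
Product: 22 [(4R,5S)-2,2-dimethyl-5-(prop-2-en-1-yl)-1,3-dioxolan-4-yl]methanol
Conditions: Ph3PCH3Br, KOt-Bu, THF, 0 °C to rt
Reagents that add atoms: methyltriphenylphosphonium bromide, C[P+](c1ccccc1)(c1ccccc1)c1ccccc1.[Br-]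
Why: Wittig methylenation of the open-chain aldehyde form of the lactol; it masks C6 as an alkene and frees the primary hydroxyl on the future C2.

Step 16
Reactants: 22 [(4R,5S)-2,2-dimethyl-5-(prop-2-en-1-yl)-1,3-dioxolan-4-yl]methanol
Product: 23 (4S,5S)-2,2-dimethyl-5-(prop-2-en-1-yl)-1,3-dioxolane-4-carbaldehyde
Conditions: Dess–Martin periodinane, NaHCO3, CH2Cl2, 0 °C to rt
Reagents that add atoms: none
Why: Dess–Martin oxidation; the neutral conditions should keep the cis-dioxolane aldehyde from epimerising.

Step 17
Reactants: 23 (4S,5S)-2,2-dimethyl-5-(prop-2-en-1-yl)-1,3-dioxolane-4-carbaldehyde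
Product: 24 (4R,5S)-4-(2,2-dibromoethenyl)-2,2-dimethyl-5-(prop-2-en-1-yl)-1,3-dioxolane
Conditions: CBr4, PPh3, Zn, CH2Cl2, rt; then 23, 0 °C to rt
Reagents that add atoms: carbon tetrabromide, BrC(Br)(Br)Br
Why: First stage of the Corey–Fuchs alkyne synthesis; the preformed, base-free dibromomethylene ylide olefinates the aldehyde and adds C1.

Step 18
Reactants: 24 (4R,5S)-4-(2,2-dibromoethenyl)-2,2-dimethyl-5-(prop-2-en-1-yl)-1,3-dioxolane
Product: 26 {[(4R,5S)-2,2-dimethyl-5-(prop-2-en-1-yl)-1,3-dioxolan-4-yl]ethynyl}tri(propan-2-yl)silane, via lithium acetylide 25 (not isolated)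
Conditions: n-BuLi (2.1 equiv), THF, −78 °C; then i-Pr3SiOTf, −78 °C to rt
Reagents that add atoms: tri(propan-2-yl)silyl trifluoromethanesulfonate, CC(C)[Si](OS(=O)(=O)C(F)(F)F)(C(C)C)C(C)C
Why: Second stage of the Corey–Fuchs sequence; bromine–lithium exchange, rearrangement to the alkyne and deprotonation give the acetylide, which is silylated in the same flask. The bulky silyl group protects the C1–C2 alkyne in steps 20 and 23.

Step 19
Reactants: 26 {[(4R,5S)-2,2-dimethyl-5-(prop-2-en-1-yl)-1,3-dioxolan-4-yl]ethynyl}tri(propan-2-yl)silane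
Product: 27 {(4S,5R)-2,2-dimethyl-5-[(tri(propan-2-yl)silyl)ethynyl]-1,3-dioxolan-4-yl}acetaldehyde
Conditions: OsO4 (cat.), NaIO4, 2,6-lutidine, dioxane/H2O, rt
Reagents that add atoms: sodium periodate, [Na+].[O-]I(=O)(=O)=O
Why: Lemieux–Johnson cleavage of the terminal alkene; OsO4 dihydroxylates alkenes far faster than silylated alkynes, and the lutidine buffer should protect the acetonide and the β-alkoxy aldehyde.

Step 20
Reactants: 19 (2S,3R,5S,6R)-3,5-dibromo-2-ethyl-6-ethynyloxane; 27 {(4S,5R)-2,2-dimethyl-5-[(tri(propan-2-yl)silyl)ethynyl]-1,3-dioxolan-4-yl}acetaldehyde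
Product: 29 1-[(2R,3S,5R,6S)-3,5-dibromo-6-ethyloxan-2-yl]-4-{(4S,5R)-2,2-dimethyl-5-[(tri(propan-2-yl)silyl)ethynyl]-1,3-dioxolan-4-yl}but-1-yn-3-ol (both C6 epimers), via alkynylmagnesium bromide 28 (not isolated)
Conditions: EtMgBr, THF, rt; then 27, −78 to 0 °C; aq. NH4Cl
Reagents that add atoms: none
Why: Deprotonation of the terminal alkyne by a Grignard reagent, which leaves secondary alkyl bromides alone, followed by 1,2-addition to the aldehyde; this forms the C6–C7 bond. The C6 configuration is not controlled here and is reset in steps 21 and 22.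

Step 21
Reactants: 29 C6-epimeric propargylic alcohols
Product: 30 1-[(2R,3S,5R,6S)-3,5-dibromo-6-ethyloxan-2-yl]-4-{(4S,5R)-2,2-dimethyl-5-[(tri(propan-2-yl)silyl)ethynyl]-1,3-dioxolan-4-yl}but-1-yn-3-one
Conditions: Dess–Martin periodinane, NaHCO3, CH2Cl2, 0 °C
Reagents that add atoms: none
Why: Dess–Martin oxidation of a propargylic alcohol to the ynone; both epimers converge on one compound under non-basic conditions.

Step 22
Reactants: 30 ynone
Product: 31 (3S)-1-[(2R,3S,5R,6S)-3,5-dibromo-6-ethyloxan-2-yl]-4-{(4S,5R)-2,2-dimethyl-5-[(tri(propan-2-yl)silyl)ethynyl]-1,3-dioxolan-4-yl}but-1-yn-3-ol (6S in chain numbering)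
Conditions: RuCl[(S,S)-TsDPEN](p-cymene) (cat.), HCO2H/Et3N, CH2Cl2, rt
Reagents that add atoms: none
Why: Noyori asymmetric transfer hydrogenation of an alkynyl ketone; the alkyne takes the place of the aryl group, so the (S,S)-catalyst should give the 6S carbinol under catalyst control. The slightly acidic medium avoids β-elimination of the C4 oxygen.

Step 23
Reactants: 31 (6S)-propargylic alcohol
Product: 32 (1Z,3S)-1-[(2R,3S,5R,6S)-3,5-dibromo-6-ethyloxan-2-yl]-4-{(4S,5R)-2,2-dimethyl-5-[(tri(propan-2-yl)silyl)ethynyl]-1,3-dioxolan-4-yl}but-1-en-3-ol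
Conditions: H2 (1 atm), Pd/CaCO3 poisoned with Pb(OAc)2 (Lindlar catalyst), quinoline, EtOAc, rt
Reagents that add atoms: none
Why: Lindlar semi-hydrogenation by syn addition gives the (Z)-C7=C8 alkene; the hindered silyl-capped alkyne and the alkyl bromides should be left alone.

Step 24
Reactants: 32 (Z)-allylic alcohol
Product: 33 tert-butyldimethylsilyl ether of 32 at the C6 oxygen
Conditions: TBSCl, imidazole, DMF, rt
Reagents that add atoms: tert-butyl(chloro)dimethylsilane, CC(C)(C)[Si](C)(C)Cl
Why: Silylation of the allylic alcohol; it keeps the C6 oxygen out of the etherification and the mesylation and allows its release by fluoride in the last step.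

Step 25
Reactants: 33 C6 silyl ether
Product: 35 (1R)-1-{(2S,3S,5S)-5-[(R)-bromo((2S,3S,5R,6S)-3,5-dibromo-6-ethyloxan-2-yl)methyl]-4-[(tert-butyldimethylsilyl)oxy]oxolan-2-yl}-3-[tri(propan-2-yl)silyl]prop-2-yn-1-ol (oxolane C2 = C4 4S, C4 = C6 6S, C5 = C7 7S; bromomethine C8 8R; carbinol C3 3R), via hemiketal 34 (not isolated)
Conditions: NBS, NaHCO3, MeCN/H2O, 0 °C
Reagents that add atoms: N-bromosuccinimide, O=C1CCC(=O)N1Br
Why: Bromoetherification with an acetal oxygen as the nucleophile, a known mode of haloetherification; the C4 oxygen opens the bromonium ion at C7 in a 5-exo closure, and the oxonium ion sheds the isopropylidene group as acetone through hemiketal 34. Anti addition to the Z alkene and the reactive rotamer with C6–H in the alkene plane should give 7S and 8R.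

Step 26
Reactants: 35 ring B alcohol
Product: 36 methanesulfonate of 35 at the C3 oxygen
Conditions: MsCl, Et3N, CH2Cl2, −20 to 0 °C
Reagents that add atoms: methanesulfonyl chloride, CS(=O)(=O)Cl
Why: Sulfonylation of the only free hydroxyl; a mesylate is reactive enough for the intramolecular displacement but should not ionise with participation of the neighbouring ring B oxygen.

Step 27
Reactants: 36 C3 mesylate
Product: 39 (1S,3S,4S,6S)-3-[(R)-bromo((2S,3S,5R,6S)-3,5-dibromo-6-ethyloxan-2-yl)methyl]-6-ethynyl-2,5-dioxabicyclo[2.2.1]heptane, via hydroxy mesylate 37 (not isolated), via silylated bicycle 38 (not isolated)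
Conditions: n-Bu4NF, THF, 0 °C to rt
Reagents that add atoms: none
Why: Fluoride cleaves the C6 silyl ether, and the alkoxide displaces the propargylic mesylate in a 5-exo-tet Williamson closure with inversion at C3, the mode used to close 2,5-dioxabicyclo[2.2.1]heptanes in bridged nucleosides. The ethynyl group ends endo with 3S configuration. The same reagent removes the alkyne silyl group.

## Compound list

1 | furan-2-ylmethanol | OCc1ccco1 | starting material
2 | tert-butyl(furan-2-ylmethoxy)diphenylsilane | CC(C)(C)[Si](OCc1ccco1)(c1ccccc1)c1ccccc1 | intermediate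
3 | N-methoxy-N-methylpropanamide | CCC(=O)N(C)OC | starting material
4 | [5-({[tert-butyl(diphenyl)silyl]oxy}methyl)furan-2-yl]lithium | [Li]c1ccc(CO[Si](c2ccccc2)(c2ccccc2)C(C)(C)C)o1 | intermediate
5 | 1-[5-({[tert-butyl(diphenyl)silyl]oxy}methyl)furan-2-yl]propan-1-one | CCC(=O)c1ccc(CO[Si](c2ccccc2)(c2ccccc2)C(C)(C)C)o1 | intermediate
6 | (1S)-1-[5-({[tert-butyl(diphenyl)silyl]oxy}methyl)furan-2-yl]propan-1-ol | CC[C@H](O)c1ccc(CO[Si](c2ccccc2)(c2ccccc2)C(C)(C)C)o1 | intermediate
7 | (3Z,6S)-1-{[tert-butyl(diphenyl)silyl]oxy}-6-hydroxyoct-3-ene-2,5-dione | CC[C@H](O)C(=O)/C=C\C(=O)CO[Si](c1ccccc1)(c1ccccc1)C(C)(C)C | intermediate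
8 | (2S,6S)-6-({[tert-butyl(diphenyl)silyl]oxy}methyl)-2-ethyl-6-hydroxy-2H-pyran-3(6H)-one | CC[C@@H]1O[C@](O)(CO[Si](c2ccccc2)(c2ccccc2)C(C)(C)C)C=CC1=O | intermediate
9 | (2S,6S)-6-({[tert-butyl(diphenyl)silyl]oxy}methyl)-2-ethyl-2H-pyran-3(6H)-one | CC[C@@H]1O[C@H](CO[Si](c2ccccc2)(c2ccccc2)C(C)(C)C)C=CC1=O | intermediate
10 | (2S,3R,6S)-6-({[tert-butyl(diphenyl)silyl]oxy}methyl)-2-ethyl-3,6-dihydro-2H-pyran-3-ol | CC[C@@H]1O[C@H](CO[Si](c2ccccc2)(c2ccccc2)C(C)(C)C)C=C[C@H]1O | intermediate
11 | (2S,3S,6S)-6-({[tert-butyl(diphenyl)silyl]oxy}methyl)-2-ethyl-3,6-dihydro-2H-pyran-3-yl 4-nitrobenzoate | CC[C@@H]1O[C@H](CO[Si](c2ccccc2)(c2ccccc2)C(C)(C)C)C=C[C@@H]1OC(=O)c1ccc(cc1)[N+](=O)[O-] | intermediate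
12 | (2S,3S,6S)-6-({[tert-butyl(diphenyl)silyl]oxy}methyl)-2-ethyl-3,6-dihydro-2H-pyran-3-ol | CC[C@@H]1O[C@H](CO[Si](c2ccccc2)(c2ccccc2)C(C)(C)C)C=C[C@@H]1O | intermediate
13 | (1S,2R,4S,5R,6R)-2-({[tert-butyl(diphenyl)silyl]oxy}methyl)-4-ethyl-3,7-dioxabicyclo[4.1.0]heptan-5-ol | CC[C@@H]1O[C@H](CO[Si](c3ccccc3)(c3ccccc3)C(C)(C)C)[C@@H]2O[C@@H]2[C@@H]1O | intermediate
14 | (2R,3R,5S,6S)-2-({[tert-butyl(diphenyl)silyl]oxy}methyl)-6-ethyloxane-3,5-diol | CC[C@@H]1O[C@H](CO[Si](c2ccccc2)(c2ccccc2)C(C)(C)C)[C@H](O)C[C@@H]1O | intermediate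
15 | (2R,3R,5S,6S)-2-({[tert-butyl(diphenyl)silyl]oxy}methyl)-6-ethyloxane-3,5-diyl bis(trifluoromethanesulfonate) | CC[C@@H]1O[C@H](CO[Si](c2ccccc2)(c2ccccc2)C(C)(C)C)[C@H](OS(=O)(=O)C(F)(F)F)C[C@@H]1OS(=O)(=O)C(F)(F)F | intermediate
16 | tert-butyl{[(2R,3S,5R,6S)-3,5-dibromo-6-ethyloxan-2-yl]methoxy}diphenylsilane | CC[C@@H]1O[C@H](CO[Si](c2ccccc2)(c2ccccc2)C(C)(C)C)[C@@H](Br)C[C@H]1Br | intermediate
17 | [(2R,3S,5R,6S)-3,5-dibromo-6-ethyloxan-2-yl]methanol | CC[C@@H]1O[C@H](CO)[C@@H](Br)C[C@H]1Br | intermediate
18 | (2R,3S,5R,6S)-3,5-dibromo-6-ethyloxane-2-carbaldehyde | CC[C@@H]1O[C@H](C=O)[C@@H](Br)C[C@H]1Br | intermediate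
19 | (2S,3R,5S,6R)-3,5-dibromo-2-ethyl-6-ethynyloxane | CC[C@@H]1O[C@H](C#C)[C@@H](Br)C[C@H]1Br | intermediate
20 | 2-deoxy-D-ribose (open-chain form shown) | O=CC[C@H](O)[C@H](O)CO | starting material
21 | 2-deoxy-3,4-O-isopropylidene-D-ribopyranose (anomeric mixture) | OC1C[C@@H]2OC(C)(C)O[C@@H]2CO1 | intermediate
22 | [(4R,5S)-2,2-dimethyl-5-(prop-2-en-1-yl)-1,3-dioxolan-4-yl]methanol | C=CC[C@@H]1OC(C)(C)O[C@@H]1CO | intermediate
23 | (4S,5S)-2,2-dimethyl-5-(prop-2-en-1-yl)-1,3-dioxolane-4-carbaldehyde | C=CC[C@@H]1OC(C)(C)O[C@@H]1C=O | intermediate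
24 | (4R,5S)-4-(2,2-dibromoethenyl)-2,2-dimethyl-5-(prop-2-en-1-yl)-1,3-dioxolane | C=CC[C@@H]1OC(C)(C)O[C@@H]1C=C(Br)Br | intermediate
25 | {[(4R,5S)-2,2-dimethyl-5-(prop-2-en-1-yl)-1,3-dioxolan-4-yl]ethynyl}lithium | C=CC[C@@H]1OC(C)(C)O[C@@H]1C#C[Li] | intermediate
26 | {[(4R,5S)-2,2-dimethyl-5-(prop-2-en-1-yl)-1,3-dioxolan-4-yl]ethynyl}tri(propan-2-yl)silane | C=CC[C@@H]1OC(C)(C)O[C@@H]1C#C[Si](C(C)C)(C(C)C)C(C)C | intermediate
27 | {(4S,5R)-2,2-dimethyl-5-[(tri(propan-2-yl)silyl)ethynyl]-1,3-dioxolan-4-yl}acetaldehyde | O=CC[C@@H]1OC(C)(C)O[C@@H]1C#C[Si](C(C)C)(C(C)C)C(C)C | intermediate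
28 | {[(2R,3S,5R,6S)-3,5-dibromo-6-ethyloxan-2-yl]ethynyl}magnesium bromide | CC[C@@H]1O[C@H](C#C[Mg]Br)[C@@H](Br)C[C@H]1Br | intermediate
29 | 1-[(2R,3S,5R,6S)-3,5-dibromo-6-ethyloxan-2-yl]-4-{(4S,5R)-2,2-dimethyl-5-[(tri(propan-2-yl)silyl)ethynyl]-1,3-dioxolan-4-yl}but-1-yn-3-ol, both C6 epimers | CC[C@@H]1O[C@H](C#CC(O)C[C@@H]2OC(C)(C)O[C@@H]2C#C[Si](C(C)C)(C(C)C)C(C)C)[C@@H](Br)C[C@H]1Br | intermediate
30 | 1-[(2R,3S,5R,6S)-3,5-dibromo-6-ethyloxan-2-yl]-4-{(4S,5R)-2,2-dimethyl-5-[(tri(propan-2-yl)silyl)ethynyl]-1,3-dioxolan-4-yl}but-1-yn-3-one | CC[C@@H]1O[C@H](C#CC(=O)C[C@@H]2OC(C)(C)O[C@@H]2C#C[Si](C(C)C)(C(C)C)C(C)C)[C@@H](Br)C[C@H]1Br | intermediate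
31 | (3S)-1-[(2R,3S,5R,6S)-3,5-dibromo-6-ethyloxan-2-yl]-4-{(4S,5R)-2,2-dimethyl-5-[(tri(propan-2-yl)silyl)ethynyl]-1,3-dioxolan-4-yl}but-1-yn-3-ol | CC[C@@H]1O[C@H](C#C[C@@H](O)C[C@@H]2OC(C)(C)O[C@@H]2C#C[Si](C(C)C)(C(C)C)C(C)C)[C@@H](Br)C[C@H]1Br | intermediate
32 | (1Z,3S)-1-[(2R,3S,5R,6S)-3,5-dibromo-6-ethyloxan-2-yl]-4-{(4S,5R)-2,2-dimethyl-5-[(tri(propan-2-yl)silyl)ethynyl]-1,3-dioxolan-4-yl}but-1-en-3-ol | CC[C@@H]1O[C@H](/C=C\[C@@H](O)C[C@@H]2OC(C)(C)O[C@@H]2C#C[Si](C(C)C)(C(C)C)C(C)C)[C@@H](Br)C[C@H]1Br | intermediate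
33 | tert-butyldimethylsilyl ether of 32 at the C6 oxygen | CC[C@@H]1O[C@H](/C=C\[C@@H](O[Si](C)(C)C(C)(C)C)C[C@@H]2OC(C)(C)O[C@@H]2C#C[Si](C(C)C)(C(C)C)C(C)C)[C@@H](Br)C[C@H]1Br | intermediate
34 | 2-hydroxypropan-2-yl ether (hemiketal) of 35 at the C3 oxygen | CC[C@@H]1O[C@H]([C@H](Br)[C@H]2O[C@@H](C[C@@H]2O[Si](C)(C)C(C)(C)C)[C@H](OC(C)(C)O)C#C[Si](C(C)C)(C(C)C)C(C)C)[C@@H](Br)C[C@H]1Br | intermediate
35 | (1R)-1-{(2S,3S,5S)-5-[(R)-bromo((2S,3S,5R,6S)-3,5-dibromo-6-ethyloxan-2-yl)methyl]-4-[(tert-butyldimethylsilyl)oxy]oxolan-2-yl}-3-[tri(propan-2-yl)silyl]prop-2-yn-1-ol; chain descriptors 3R,4S,6S,7S,8R | CC[C@@H]1O[C@H]([C@H](Br)[C@H]2O[C@@H](C[C@@H]2O[Si](C)(C)C(C)(C)C)[C@H](O)C#C[Si](C(C)C)(C(C)C)C(C)C)[C@@H](Br)C[C@H]1Br | intermediate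
36 | methanesulfonate of 35 at the C3 oxygen | CC[C@@H]1O[C@H]([C@H](Br)[C@H]2O[C@@H](C[C@@H]2O[Si](C)(C)C(C)(C)C)[C@H](OS(C)(=O)=O)C#C[Si](C(C)C)(C(C)C)C(C)C)[C@@H](Br)C[C@H]1Br | intermediate
37 | C6 hydroxy, C3 methanesulfonate (36 without the O-silyl group) | CC[C@@H]1O[C@H]([C@H](Br)[C@H]2O[C@@H](C[C@@H]2O)[C@H](OS(C)(=O)=O)C#C[Si](C(C)C)(C(C)C)C(C)C)[C@@H](Br)C[C@H]1Br | intermediate
38 | C1 tri(propan-2-yl)silyl derivative of 39 | CC(C)[Si](C(C)C)(C(C)C)C#C[C@@H]1O[C@H]2C[C@@H]1O[C@@H]2[C@@H](Br)[C@H]1O[C@@H](CC)[C@H](Br)C[C@@H]1Br | intermediate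
39 | (1S,3S,4S,6S)-3-[(R)-bromo((2S,3S,5R,6S)-3,5-dibromo-6-ethyloxan-2-yl)methyl]-6-ethynyl-2,5-dioxabicyclo[2.2.1]heptane | C#C[C@@H]1O[C@H]2C[C@@H]1O[C@@H]2[C@@H](Br)[C@H]1O[C@@H](CC)[C@H](Br)C[C@@H]1Br | target

## Step count and least certain steps

Total step count: 27. Longest linear sequence: 21 steps (steps 1–13 and 20–27, from 1 to 39). The branch from 20 to 27 has 6 steps (14–19).

**Step 4 (key step).** The most likely failure is over-oxidation. The enone product or the secondary alcohol may be oxidised further once the furan is consumed. The bromonium stage may also be diverted to ring bromination when water adds too slowly. As a fallback, 6 would be electrolysed in methanol with NaBr as electrolyte. This should give the bis-ketal (1S)-1-[5-({[tert-butyl(diphenyl)silyl]oxy}methyl)-2,5-dimethoxy-2,5-dihydrofuran-2-yl]propan-1-ol F1. F1 can be purified and is then hydrolysed and rearranged with dilute aqueous H2SO4 in THF. The route is rejoined at 8. Oxidation and ring closure are thereby separated.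

**Step 10.** Elimination may compete with substitution. Each axial sulfonate has two antiperiplanar axial hydrogens, and loss of one towards C9 would give an enol ether. The second displacement may also stall. As a fallback, 14 would be heated with CBr4 and tri-n-octylphosphine in toluene. The two hydroxyls are then activated one after the other as oxyphosphonium ions, and no amine base is present. This leads directly to 16.

**Step 13.** The aldehyde 18 has an acidic C9–H and a β-bromide on C10. Base-induced loss of HBr, or epimerisation at C9, may outrun the addition of the lithiated diazo reagent. As a fallback, 18 would be converted under neutral conditions (CBr4, PPh3, Zn) into (2R,3S,5R,6S)-3,5-dibromo-2-(2,2-dibromoethenyl)-6-ethyloxane F2. F2 no longer has an activated C9–H. Treatment with n-BuLi at −78 °C and trapping of the acetylide with aldehyde 27 would rejoin the route at 29.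

**Step 25.** Ring closure may take the endo course at C8 and give a six-membered ether. The other acetal oxygen may attack, or water may capture the bromonium ion. Poor facial selectivity is less likely because of the allylic strain of the Z alkene. As a fallback, the acetonide of 33 would first be hydrolysed (CeCl3·7H2O, oxalic acid, MeCN). This gives the diol (silyl ether at C6, free hydroxyls at C3 and C4) F3. The free C4 hydroxyl would then be cyclised with 2,4,4,6-tetrabromocyclohexa-2,5-dienone in dry CH2Cl2, where no external nucleophile is present. The route is rejoined at 35.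

**Step 27.** Fluoride is basic and nucleophilic. It may cause dehydrobromination at C8 or substitution and elimination at the propargylic mesylate before the hindered silyl ether is cleaved. The strained ring closure may then be too slow. As a fallback, 35 would be desilylated at oxygen with HF·pyridine to the C3,C6-diol F4. F4 would be closed by Mitsunobu cyclodehydration (PPh3, DIAD, toluene). Only activation of the propargylic hydroxyl can lead to a ring, so this should give 38 without a free alkoxide. The alkyne silyl group of 38 would then be removed with AgF in MeCN followed by dilute HCl, giving 39.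

## Further compounds

F1 | step 4 | (1S)-1-[5-({[tert-butyl(diphenyl)silyl]oxy}methyl)-2,5-dimethoxy-2,5-dihydrofuran-2-yl]propan-1-ol (mixture at both ketal carbons) | CC[C@H](O)C1(OC)C=CC(CO[Si](c2ccccc2)(c2ccccc2)C(C)(C)C)(OC)O1
F0 | step 10 | none | none
F2 | step 13 | (2R,3S,5R,6S)-3,5-dibromo-2-(2,2-dibromoethenyl)-6-ethyloxane | CC[C@@H]1O[C@H](C=C(Br)Br)[C@@H](Br)C[C@H]1Br
F3 | step 25 | C3,C4-diol from 33 (C6 silyl ether, Z alkene) | CC[C@@H]1O[C@H](/C=C\[C@@H](O[Si](C)(C)C(C)(C)C)C[C@H](O)[C@H](O)C#C[Si](C(C)C)(C(C)C)C(C)C)[C@@H](Br)C[C@H]1Br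
F4 | step 27 | C3,C6-diol from 35 | CC[C@@H]1O[C@H]([C@H](Br)[C@H]2O[C@@H](C[C@@H]2O)[C@H](O)C#C[Si](C(C)C)(C(C)C)C(C)C)[C@@H](Br)C[C@H]1Br
A1 | alternative 1 | cis-2,5-dialkynyltetrahydrofuran-3-one with the C1–C15 chain, silylated at C1 | CC(C)[Si](C(C)C)(C(C)C)C#C[C@@H]1O[C@@H](CC1=O)C#C[C@H]2O[C@@H](CC)[C@H](Br)C[C@@H]2Br
A2 | alternative 2 | cis-6-ethyl-3-(4-methoxybenzyloxy)-3,6-dihydro-2H-pyran-2-carboxylic acid | OC(=O)[C@H]1O[C@@H](CC)C=C[C@H]1OCc1ccc(OC)cc1
A3 | alternative 3 | tert-butyl{[(2R,3S,5R,6S)-3,5-dibromo-6-ethyloxan-2-yl]methoxy}diphenylsilane | CC(C)(C)[Si](c1ccccc1)(c1ccccc1)OC[C@H]1O[C@@H](CC)[C@H](Br)C[C@@H]1Br
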